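**Plan** (germacrane numbering: ring C1–C10, lactone branch C11–C13 on C7, C14 on C10, C15 on C4)

1. Late cuts: the O8 acrylate ester, the C14 acetate, the C15 aldehyde (from CH2OPMB), C11=C13, then the lactone O–C6 bond (closed with inversion), which leaves a C6 ketone.
2. Central cut: C1=C10 and C4=C5 are both ring-cis, so C4=C5 can sit in a cyclohexene ring A (C1–C6) and C1=C10 can be the alkene set free when the C1–C6 bond shared with ring B (C1, C6–C10) is broken, a C6 hydroxyl pushing and a C10 spiro-epoxide (C10–O–C14) leaving.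
3. The cis-decalin is cut at C1–C6 and C2–C3 (intramolecular Diels–Alder of a C3=C4–C5=C6 enol-lactone diene with a C10 vinyl ketone), the diene at C4–C5 and O–C6 (palladium cyclisation–coupling of a 4-alkynoic acid with a 2-bromoallyl ether), the alkyne at C5≡C6 and the chain at C7–C8 (syn-aldol).
4. Forward: chain by aldol, alkyne, lactone ring with diene, rings A and B in one cycloaddition, spiro-epoxide, ring opening to the ten-membered ring, lactone re-closure, then C13, the esters and the enal.
5. Stereochemistry: C7 and C8 come from the (R)-oxazolidinone syn-aldol; C6, C1 and C10 of the decalin are relayed from C7 through the lactone ring and are temporary; the two Z alkenes come from ring A and from the anti-periplanar fragmentation; C6 is set by peripheral hydride reduction followed by Mitsunobu inversion.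

Key step: step 17

Remarks on the chemistry:
- Aldehyde 5 is racemic at C10, so 11–18, 22 and 23 are pairs of C10 epimers (their SMILES leave C10 open). The centre becomes the ketone in step 14.
- Compounds 6, 19, 20 and 39 are taken as commercial.
- The acid is carried as a tert-butyl ester because a methyl ester would lactonise onto the C8 hydroxyl after the aldol, and a C12 ester would lactonise onto the C6 titanium alkoxide in the key step.

**Route**

Step 1
Reactants: 1 penta-1,4-dien-3-ol
Product: 2 3-(triethylsilyloxy)penta-1,4-diene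
Conditions: Et3SiCl, imidazole, CH2Cl2, 0 °C → rt
Reagents that add atoms: chlorotriethylsilane, CC[Si](Cl)(CC)CC
Why: Silylation of the secondary alcohol; triethylsilyl is chosen so that the C10 oxygen can be freed in step 13 beside a tert-butyldimethylsilyl ether at C8.

Step 2
Reactants: 2 3-(triethylsilyloxy)penta-1,4-diene
Product: 4 rac-3-(triethylsilyloxy)pent-4-en-1-ol, via B-alkyl-9-BBN adduct 3 (not isolated)
Conditions: 9-BBN (0.5 equiv per 2), THF, 0 °C → rt; then NaOH, H2O2, 0 °C
Reagents that add atoms: 9-borabicyclo[3.3.1]nonane, B1C2CCCC1CCC2 (carried in 3); hydrogen peroxide, OO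
Why: Anti-Markovnikov hydroboration–oxidation of one of the two equivalent vinyl groups (diene in excess to limit double addition) gives the primary alcohol that becomes C8, while the carbinol carbon (later C10) is formed racemic, which is of no consequence.

Step 3
Reactants: 4 rac-3-(triethylsilyloxy)pent-4-en-1-ol
Product: 5 rac-3-(triethylsilyloxy)pent-4-enal
Conditions: Dess–Martin periodinane, NaHCO3, CH2Cl2, 0 °C → rt
Reagents that add atoms: none
Why: Dess–Martin oxidation of the primary alcohol under buffered conditions, which a β-silyloxy aldehyde tolerates without elimination.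

Step 4
Reactants: 6 4-tert-butoxy-4-oxobutanoic acid; 7 (R)-4-benzyl-2-oxazolidinone
Product: 9 tert-butyl 4-[(4R)-4-benzyl-2-oxooxazolidin-3-yl]-4-oxobutanoate, via mixed pivalic anhydride 8 (not isolated)
Conditions: t-BuCOCl, Et3N, THF, −20 °C; then 7, LiCl, −20 °C → rt
Reagents that add atoms: pivaloyl chloride, CC(C)(C)C(Cl)=O (carried in 8)
Why: N-acylation of the oxazolidinone through the mixed anhydride, whose less hindered succinyl carbonyl is the one attacked.

Step 5
Reactants: 9 tert-butyl 4-[(4R)-4-benzyl-2-oxooxazolidin-3-yl]-4-oxobutanoate; 5 rac-3-(triethylsilyloxy)pent-4-enal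
Product: 12 tert-butyl (3R,4S)-3-[(4R)-4-benzyl-2-oxooxazolidine-3-carbonyl]-4-hydroxy-6-(triethylsilyloxy)oct-7-enoate (C7 R, C8 S, both C10 epimers), via boron enolate 10 (not isolated), via boron aldolate 11 (not isolated)
Conditions: Bu2BOTf, iPr2NEt, CH2Cl2, −78 → 0 °C; then 5, −78 → 0 °C; then pH 7 buffer, MeOH, H2O2, 0 °C
Reagents that add atoms: dibutylboron trifluoromethanesulfonate, CCCCB(CCCC)OS(=O)(=O)C(F)(F)F (carried in 10 and 11)
Why: Evans syn-aldol, in which only the imide α-CH2 (C7) is enolised to the Z enolate, which adds to the aldehyde through a closed chair transition state on the face remote from the benzyl group and so sets C7 (R) and C8 (S) syn, while the tert-butyl ester does not lactonise onto the new hydroxyl.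

Step 6
Reactants: 12 syn-aldol adduct
Product: 13 C8 tert-butyldimethylsilyl ether of 12
Conditions: t-BuMe2SiOTf, 2,6-lutidine, CH2Cl2, −78 °C
Reagents that add atoms: tert-butyldimethylsilyl trifluoromethanesulfonate, CC(C)(C)[Si](C)(C)OS(=O)(=O)C(F)(F)F
Why: Silylation of the hindered β-hydroxy imide with the silyl triflate at low temperature, where retro-aldol and ester cleavage do not compete.

Step 7
Reactants: 13 C8 tert-butyldimethylsilyl ether of 12
Product: 14 tert-butyl 4-(tert-butyldimethylsilyloxy)-3-(hydroxymethyl)-6-(triethylsilyloxy)oct-7-enoate (C7 and C8 as in 12)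
Conditions: LiBH4, MeOH (1 equiv), THF, 0 °C
Reagents that add atoms: none
Why: Reductive removal of the auxiliary, LiBH4 attacking the exocyclic imide carbonyl (C6) while the tert-butyl ester and the silyl ethers stay and 7 is recovered.

Step 8
Reactants: 14 primary alcohol
Product: 15 tert-butyl 4-(tert-butyldimethylsilyloxy)-3-formyl-6-(triethylsilyloxy)oct-7-enoate
Conditions: Dess–Martin periodinane, NaHCO3, CH2Cl2, 0 °C; used at once
Reagents that add atoms: none
Why: Dess–Martin oxidation gives the α-branched aldehyde under buffered conditions that should not epimerise C7.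

Step 9
Reactants: 15 aldehyde
Product: 16 tert-butyl 4-(tert-butyldimethylsilyloxy)-3-ethynyl-6-(triethylsilyloxy)oct-7-enoate
Conditions: Ohira–Bestmann reagent, K2CO3, MeOH, 0 °C → rt
Reagents that add atoms: dimethyl (1-diazo-2-oxopropyl)phosphonate, CC(=O)C(=[N+]=[N-])P(=O)(OC)OC
Why: Seyferth–Gilbert homologation with the Ohira–Bestmann reagent turns the C6 aldehyde into the terminal alkyne C6≡C5 under conditions mild enough for the C7 stereocentre and the β-silyloxy group.

Step 10
Reactants: 16 alkynyl tert-butyl ester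
Product: 18 4-(tert-butyldimethylsilyloxy)-3-ethynyl-6-(triethylsilyloxy)oct-7-enoic acid, via trimethylsilyl ester 17 (not isolated)
Conditions: Me3SiOTf, 2,6-lutidine, CH2Cl2, 0 °C; then pH 5 phosphate buffer, MeOH
Reagents that add atoms: trimethylsilyl trifluoromethanesulfonate, C[Si](C)(C)OS(=O)(=O)C(F)(F)F (carried in 17)
Why: Silyl triflate cleavage of the tert-butyl ester (O-silylation, loss of 2-methylpropene) and hydrolysis of the silyl ester on work-up free the C12 acid without a protic acid strong enough to touch the silyl ethers.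

Step 11
Reactants: 19 2,3-dibromoprop-1-ene; 20 4-methoxybenzyl alcohol
Product: 21 2-bromo-3-(4-methoxybenzyloxy)prop-1-ene
Conditions: NaH, THF, 0 °C; then 19, Bu4NI (cat.), 0 °C → rt
Reagents that add atoms: none
Why: Williamson ether synthesis, the alkoxide displacing only the allylic bromide because the vinylic bromide is inert to SN2.

Step 12
Reactants: 18 alkynoic acid; 21 2-bromo-3-(4-methoxybenzyloxy)prop-1-ene
Product: 22 (E)-enol lactone diene: γ-lactone O6–C12(=O)–C11–C7 with exocyclic C6=C5–C4(CH2OPMB)=C3H2, C4 cis to C7, C7 carrying the C8(OTBS)–C9–C10(OTES)–C1=C2 chain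
Conditions: Pd(OAc)2 (5 mol %), PPh3 (20 mol %), K2CO3, Bu4NCl, MeCN, 60 °C
Reagents that add atoms: none
Why: Palladium-catalysed cyclisation–coupling of a 4-alkynoic acid with a vinyl halide, in which oxidative addition of zerovalent palladium to 21, anti attack of the C12 carboxylate on the alkyne held by divalent alkenylpalladium (5-exo-dig) and reductive elimination put C4 trans to the ring oxygen and cis to C7, so the diene is formed with its tether atom C7 on the inside position.

Step 13
Reactants: 22 (E)-enol lactone diene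
Product: 23 C10 allylic alcohol of 22
Conditions: HF·pyridine, pyridine, THF, 0 °C
Reagents that add atoms: none
Why: Buffered fluoride cleaves the secondary triethylsilyl ether much faster than the tert-butyldimethylsilyl ether and leaves the enol lactone and the PMB ether alone.

Step 14
Reactants: 23 C10 allylic alcohol
Product: 25 tricyclic keto lactone: cis-fused decalin (ring A C1–C6 with C4=C5 and C4–CH2OPMB; ring B C1, C6–C10 with C10 ketone and C8–OTBS) bridged by the γ-lactone O6–C12–C11–C7; O6, H1 and C11 on one face of ring B, O8, C2 and C5 on the other, via trienone 24 (not isolated)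
Conditions: Dess–Martin periodinane, NaHCO3, CH2Cl2, 0 °C → rt; filtration, solvent switch; toluene, BHT, 100 °C
Reagents that add atoms: none
Why: Oxidation gives the vinyl ketone, whose intramolecular Diels–Alder reaction joins C1 to C6 and C2 to C3; with C7 on the inside of the diene only the cis-fused decalin can form, the enone must reach the diene face that carries C8 on the lactone ring so that O6 ends cis to H1 and to C11 with the C7 and C8 substituents equatorial on chair ring B, and the acyloxy-bearing terminus C6 bonds to the enone α-carbon C1 as the electronics demand.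

Step 15
Reactants: 25 tricyclic keto lactone
Product: 26 tricyclic epoxy lactone: C10 spiro-epoxide with C14 cis to O6 and H1, epoxide oxygen cis to C2
Conditions: Me3S+ I−, KN(SiMe3)2, THF, −10 °C; then 25, −10 → 0 °C
Reagents that add atoms: trimethylsulfonium iodide, C[S+](C)C.[I-]
Why: Corey–Chaykovsky epoxidation, the unstabilised ylide adding irreversibly and axially to the C10 ketone from the convex face of ring B, anti to the axial C1–C2 bond, so that C14 becomes axial and cis to O6 and the epoxide oxygen equatorial, while the equatorial C1–H is poorly aligned for enolisation and loss of the C6 acyloxy group should stay slow.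

Step 16
Reactants: 26 tricyclic epoxy lactone
Product: 27 lithium carboxylate of the cis-fused 6-hydroxydecalin 10-spiro-epoxide (C7–CH2CO2Li, C8–OTBS, C4–CH2OPMB)
Conditions: LiOH·H2O, THF/H2O, 0 °C → rt; evaporation, azeotropic drying with toluene
Reagents that add atoms: lithium hydroxide, [Li+].[OH-]
Why: Saponification of the γ-lactone frees the tertiary C6 hydroxyl, and the acid is kept as its lithium salt because the free cis-hydroxy acid would close back to the lactone.

Step 17
Reactants: 27 lithium carboxylate of the epoxy alcohol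
Product: 28 (1(10)E,4E)-cyclodeca-1(10),4-dien-6-one keto acid with free C14 hydroxyl (C7–CH2CO2H, C8–OTBS, C4–CH2OPMB)
Conditions: Ti(OiPr)4 (3 equiv), THF/CH2Cl2, 0 °C → rt; cold 0.5 M HCl work-up
Reagents that add atoms: none
Why: Ti(OiPr)4 exchanges onto the tertiary C6 alkoxide and binds the epoxide oxygen, and heterolysis of the tertiary C10–O bond is concerted with cleavage of the anti-periplanar C1–C6 bond, so that C6 becomes the ketone of the C4=C5–C6=O enone, C1=C10 is formed and the epoxide oxygen leaves on C14 as the alkoxide of the allylic alcohol. The closest known reaction type is the Lewis acid promoted Grob-type fragmentation of bicyclic 3,4-epoxy alcohols to medium-ring enones. No ring is closed by bond formation: the ten-membered ring appears by ring opening, when the bond shared by the six-membered rings A and B is cut, driven by release of epoxide strain and by formation of the conjugated carbonyl. No stereocentre is created (C1, C6 and C10 become trigonal, C7 and C8 are untouched); the C1=C10 geometry is fixed stereospecifically, because in the chair–chair conformer with the C7 and C8 substituents equatorial the C10–O bond is equatorial and anti to C1–C6 while C1–C2 is axial and gauche to C10–C9, so C2 and C9 end cis and C14 trans to C2, and C4=C5 stays ring-cis because it never leaves ring A. The step needs fragmentation to win over attack of the C6 oxygen on C14 and over hydride shift at C10, which the aligned tertiary C10–O bond, the cis ring fusion and the equatorial epoxide oxygen built in steps 14 and 15 should secure. The neutral titanium medium should also keep the β-silyloxy group at C8 and the configuration at C7 of the new ketone intact, and the carboxylate cannot re-lactonise.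

Step 18
Reactants: 28 keto acid with free C14 hydroxyl
Product: 30 keto acid with C14–OTBS, via bis-silyl compound 29 (not isolated)
Conditions: t-BuMe2SiCl, imidazole, DMF, 0 °C → rt; then aq. NaHCO3, MeOH, rt; pH 5 buffer
Reagents that add atoms: tert-butyldimethylsilyl chloride, CC(C)(C)[Si](C)(C)Cl
Why: Silylation of the primary C14 alcohol (the acid is silylated too and freed again on work-up), so that only the C6 alcohol can be activated in step 20 and C14 carries no base-sensitive ester in step 21.

Step 19
Reactants: 30 keto acid with C14–OTBS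
Product: 31 (6S)-hydroxy acid (O6 cis to the C7 acetic acid arm)
Conditions: NaBH4, CeCl3·7H2O, MeOH, −78 → −40 °C; pH 6 phosphate buffer, cold extraction, used at once
Reagents that add atoms: none
Why: Luche reduction, 1,2-selective for the enone, in which hydride should enter C6 from the ring periphery, on the face turned away from the transannular C1=C10 unit and from the C8 branch of C7, giving the (6S) alcohol, which is used cold and at once so that it does not lactonise with retention.

Step 20
Reactants: 31 (6S)-hydroxy acid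
Product: 32 6,7-trans γ-lactone (6R,7S,8S) with C8–OTBS, C14–OTBS and C15–OPMB
Conditions: PPh3, DIAD, THF, 0 °C
Reagents that add atoms: none
Why: Mitsunobu lactonisation, the C6 alkoxyphosphonium being displaced by the C12 carboxylate in a 5-exo-tet SN2 reaction that inverts C6 to R and gives the trans-fused lactone of the target.

Step 21
Reactants: 32 6,7-trans γ-lactone
Product: 36 α-methylene lactone (C11=C13), via lithium enolate 33 (not isolated), via Mannich base 34 (not isolated), via methiodide 35 (not isolated)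
Conditions: LiN(SiMe3)2, THF, −78 °C; CH2=NMe2+ I−, −78 → 0 °C; then MeI, MeOH/CH2Cl2, rt; then aq. NaHCO3, rt
Reagents that add atoms: N,N-dimethylmethyleneiminium iodide (Eschenmoser's salt), C=[N+](C)C.[I-]; iodomethane, CI (carried in 35)
Why: α-Methylenation of the lactone by Mannich reaction of its enolate with Eschenmoser's salt, quaternisation and mild base elimination, the C11 configuration of 34 and 35 being of no consequence.

Step 22
Reactants: 36 α-methylene lactone
Product: 37 C8,C14-diol
Conditions: HF·pyridine, pyridine, THF, 0 °C → rt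
Reagents that add atoms: none
Why: Fluoride cleavage of both silyl ethers under buffered, non-basic conditions that spare the α-methylene lactone and the PMB ether.

Step 23
Reactants: 37 C8,C14-diol
Product: 38 C14 acetate with free C8 hydroxyl
Conditions: Ac2O (1.1 equiv), 2,4,6-collidine, CH2Cl2, −20 °C
Reagents that add atoms: acetic anhydride, CC(=O)OC(C)=O
Why: Selective acylation, the primary allylic C14 hydroxyl reacting much faster than the hindered secondary C8 hydroxyl at low temperature with one equivalent of anhydride.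

Step 24
Reactants: 39 ethyl 2-(hydroxymethyl)acrylate
Product: 40 ethyl 2-[(tert-butyldimethylsilyloxy)methyl]acrylate
Conditions: t-BuMe2SiCl, imidazole, CH2Cl2, 0 °C → rt
Reagents that add atoms: tert-butyldimethylsilyl chloride, CC(C)(C)[Si](C)(C)Cl
Why: Silylation of the primary allylic alcohol, so that the acid made from it cannot acylate itself.

Step 25
Reactants: 40 ethyl 2-[(tert-butyldimethylsilyloxy)methyl]acrylate
Product: 41 2-[(tert-butyldimethylsilyloxy)methyl]acrylic acid
Conditions: LiOH, THF/H2O, 0 °C; 1 M HCl to pH 3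
Reagents that add atoms: lithium hydroxide, [Li+].[OH-]
Why: Saponification of the ethyl ester at 0 °C, where conjugate addition of hydroxide and loss of the silyl ether should stay slow.

Step 26
Reactants: 38 C14 acetate with free C8 hydroxyl; 41 2-[(tert-butyldimethylsilyloxy)methyl]acrylic acid
Product: 43 C8 ester of 38 with the silyl-protected 2-(hydroxymethyl)acrylic acid, via mixed anhydride 42 (not isolated)
Conditions: 2,4,6-Cl3C6H2COCl, Et3N, toluene, rt; then 38, DMAP, toluene, rt
Reagents that add atoms: 2,4,6-trichlorobenzoyl chloride, O=C(Cl)c1c(Cl)cc(Cl)cc1Cl (carried in 42)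
Why: Yamaguchi esterification, the mixed anhydride acylating the secondary C8 hydroxyl under DMAP catalysis with retention at C8.

Step 27
Reactants: 43 C8 ester with C15–OPMB
Product: 44 C15 allylic alcohol
Conditions: DDQ, CH2Cl2/pH 7 buffer (10:1), 0 °C
Reagents that add atoms: none
Why: Oxidative cleavage of the PMB ether by DDQ (benzylic hydride abstraction, hydrolysis of the oxocarbenium ion), which leaves the esters, the silyl ether and the electron-poor alkenes untouched.

Step 28
Reactants: 44 C15 allylic alcohol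
Product: 45 C15 enal with silyl-protected acrylate
Conditions: MnO2, CH2Cl2, rt
Reagents that add atoms: none
Why: MnO2 oxidises only the allylic C15 alcohol to the enal, and the C4=C5 geometry is held by the ring.

Step 29
Reactants: 45 C15 enal with silyl-protected acrylate
Product: 46 target, (6R,7R,8S)
Conditions: HF·pyridine, pyridine, THF, 0 °C
Reagents that add atoms: none
Why: Final desilylation of the primary allylic silyl ether under buffered conditions that the enal, the acetate, the acrylate and the α-methylene lactone should survive.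

**Compound list**

1 | penta-1,4-dien-3-ol | C=CC(O)C=C | starting material
2 | 3-(triethylsilyloxy)penta-1,4-diene | C=CC(O[Si](CC)(CC)CC)C=C | intermediate
3 | 9-[3-(triethylsilyloxy)pent-4-en-1-yl]-9-borabicyclo[3.3.1]nonane | C=CC(O[Si](CC)(CC)CC)CCB1C2CCCC1CCC2 | intermediate
4 | rac-3-(triethylsilyloxy)pent-4-en-1-ol | OCCC(O[Si](CC)(CC)CC)C=C | intermediate
5 | rac-3-(triethylsilyloxy)pent-4-enal | O=CCC(O[Si](CC)(CC)CC)C=C | intermediate
6 | 4-tert-butoxy-4-oxobutanoic acid | CC(C)(C)OC(=O)CCC(=O)O | starting material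
7 | (R)-4-benzyl-2-oxazolidinone | O=C1N[C@H](Cc2ccccc2)CO1 | starting material
8 | 4-tert-butoxy-4-oxobutanoic pivalic anhydride | CC(C)(C)OC(=O)CCC(=O)OC(=O)C(C)(C)C | intermediate
9 | tert-butyl 4-[(4R)-4-benzyl-2-oxooxazolidin-3-yl]-4-oxobutanoate | O=C1OC[C@@H](Cc2ccccc2)N1C(=O)CCC(=O)OC(C)(C)C | intermediate
10 | (Z)-dibutylboron enolate of 9 (O–B cis to the CH2CO2tBu group) | O=C1OC[C@@H](Cc2ccccc2)N1/C(OB(CCCC)CCCC)=C/CC(=O)OC(C)(C)C | intermediate
11 | dibutylboron aldolate of 12 | O=C1OC[C@@H](Cc2ccccc2)N1C(=O)[C@H](CC(=O)OC(C)(C)C)[C@@H](OB(CCCC)CCCC)CC(O[Si](CC)(CC)CC)C=C | intermediate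
12 | tert-butyl (3R,4S)-3-[(4R)-4-benzyl-2-oxooxazolidine-3-carbonyl]-4-hydroxy-6-(triethylsilyloxy)oct-7-enoate (C7 R, C8 S; C10 epimers) | O=C1OC[C@@H](Cc2ccccc2)N1C(=O)[C@H](CC(=O)OC(C)(C)C)[C@@H](O)CC(O[Si](CC)(CC)CC)C=C | intermediate
13 | C8 tert-butyldimethylsilyl ether of 12 | O=C1OC[C@@H](Cc2ccccc2)N1C(=O)[C@H](CC(=O)OC(C)(C)C)[C@@H](O[Si](C)(C)C(C)(C)C)CC(O[Si](CC)(CC)CC)C=C | intermediate
14 | tert-butyl 4-(tert-butyldimethylsilyloxy)-3-(hydroxymethyl)-6-(triethylsilyloxy)oct-7-enoate (C7, C8 as in 12) | OC[C@H](CC(=O)OC(C)(C)C)[C@@H](O[Si](C)(C)C(C)(C)C)CC(O[Si](CC)(CC)CC)C=C | intermediate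
15 | tert-butyl 4-(tert-butyldimethylsilyloxy)-3-formyl-6-(triethylsilyloxy)oct-7-enoate | O=C[C@H](CC(=O)OC(C)(C)C)[C@@H](O[Si](C)(C)C(C)(C)C)CC(O[Si](CC)(CC)CC)C=C | intermediate
16 | tert-butyl 4-(tert-butyldimethylsilyloxy)-3-ethynyl-6-(triethylsilyloxy)oct-7-enoate | C#C[C@H](CC(=O)OC(C)(C)C)[C@@H](O[Si](C)(C)C(C)(C)C)CC(O[Si](CC)(CC)CC)C=C | intermediate
17 | trimethylsilyl ester corresponding to 16 | C#C[C@H](CC(=O)O[Si](C)(C)C)[C@@H](O[Si](C)(C)C(C)(C)C)CC(O[Si](CC)(CC)CC)C=C | intermediate
18 | 4-(tert-butyldimethylsilyloxy)-3-ethynyl-6-(triethylsilyloxy)oct-7-enoic acid | C#C[C@H](CC(=O)O)[C@@H](O[Si](C)(C)C(C)(C)C)CC(O[Si](CC)(CC)CC)C=C | intermediate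
19 | 2,3-dibromoprop-1-ene | C=C(Br)CBr | starting material
20 | 4-methoxybenzyl alcohol | COc1ccc(CO)cc1 | starting material
21 | 2-bromo-3-(4-methoxybenzyloxy)prop-1-ene | C=C(Br)COCc1ccc(OC)cc1 | intermediate
22 | (E)-enol lactone diene (C4 cis to C7; C8–OTBS, C10–OTES) | O=C1C[C@H]([C@@H](O[Si](C)(C)C(C)(C)C)CC(O[Si](CC)(CC)CC)C=C)/C(=C\C(=C)COCc2ccc(OC)cc2)O1 | intermediate
23 | C10 allylic alcohol of 22 | O=C1C[C@H]([C@@H](O[Si](C)(C)C(C)(C)C)CC(O)C=C)/C(=C\C(=C)COCc2ccc(OC)cc2)O1 | intermediate
24 | trienone (C10 vinyl ketone with the enol lactone diene) | O=C1C[C@H]([C@@H](O[Si](C)(C)C(C)(C)C)CC(=O)C=C)/C(=C\C(=C)COCc2ccc(OC)cc2)O1 | intermediate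
25 | tricyclic keto lactone (cis-decalin, C10 ketone, O6–C12 lactone cis-fused on ring B) | O=C1C[C@@H]2[C@@H](O[Si](C)(C)C(C)(C)C)CC(=O)[C@H]3CCC(COCc4ccc(OC)cc4)=C[C@@]23O1 | intermediate
26 | tricyclic epoxy lactone (C10 spiro-epoxide, C14 cis to O6) | O=C1C[C@@H]2[C@@H](O[Si](C)(C)C(C)(C)C)C[C@]4(CO4)[C@H]3CCC(COCc5ccc(OC)cc5)=C[C@@]23O1 | intermediate
27 | lithium carboxylate of the cis-fused 6-hydroxydecalin 10-spiro-epoxide | [Li+].[O-]C(=O)C[C@@H]1[C@@H](O[Si](C)(C)C(C)(C)C)C[C@]3(CO3)[C@H]2CCC(COCc4ccc(OC)cc4)=C[C@@]12O | intermediate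
28 | (1(10)E,4E)-cyclodecadien-6-one keto acid with free C14 hydroxyl | CC(C)(C)[Si](C)(C)O[C@H]1C/C(CO)=C\CC/C(COCc2ccc(OC)cc2)=C\C(=O)[C@@H]1CC(=O)O | intermediate
29 | C14 silyl ether silyl ester of 28 | CC(C)(C)[Si](C)(C)O[C@H]1C/C(CO[Si](C)(C)C(C)(C)C)=C\CC/C(COCc2ccc(OC)cc2)=C\C(=O)[C@@H]1CC(=O)O[Si](C)(C)C(C)(C)C | intermediate
30 | keto acid with C14–OTBS | CC(C)(C)[Si](C)(C)O[C@H]1C/C(CO[Si](C)(C)C(C)(C)C)=C\CC/C(COCc2ccc(OC)cc2)=C\C(=O)[C@@H]1CC(=O)O | intermediate
31 | (6S)-hydroxy acid | CC(C)(C)[Si](C)(C)O[C@H]1C/C(CO[Si](C)(C)C(C)(C)C)=C\CC/C(COCc2ccc(OC)cc2)=C\[C@H](O)[C@@H]1CC(=O)O | intermediate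
32 | 6,7-trans γ-lactone (6R,7S,8S) | CC(C)(C)[Si](C)(C)O[C@H]1C/C(CO[Si](C)(C)C(C)(C)C)=C\CC/C(COCc2ccc(OC)cc2)=C\[C@H]3OC(=O)C[C@H]13 | intermediate
33 | lithium enolate of 32 | [Li+].CC(C)(C)[Si](C)(C)O[C@H]1C/C(CO[Si](C)(C)C(C)(C)C)=C\CC/C(COCc2ccc(OC)cc2)=C\[C@H]3OC([O-])=C[C@H]13 | intermediate
34 | C11 dimethylaminomethyl lactone (C11 epimers) | CC(C)(C)[Si](C)(C)O[C@H]1C/C(CO[Si](C)(C)C(C)(C)C)=C\CC/C(COCc2ccc(OC)cc2)=C\[C@H]3OC(=O)C(CN(C)C)[C@H]13 | intermediate
35 | trimethylammonium iodide of 34 | [I-].CC(C)(C)[Si](C)(C)O[C@H]1C/C(CO[Si](C)(C)C(C)(C)C)=C\CC/C(COCc2ccc(OC)cc2)=C\[C@H]3OC(=O)C(C[N+](C)(C)C)[C@H]13 | intermediate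
36 | α-methylene lactone with C8–OTBS, C14–OTBS, C15–OPMB | CC(C)(C)[Si](C)(C)O[C@H]1C/C(CO[Si](C)(C)C(C)(C)C)=C\CC/C(COCc2ccc(OC)cc2)=C\[C@H]3OC(=O)C(=C)[C@H]13 | intermediate
37 | C8,C14-diol | O[C@H]1C/C(CO)=C\CC/C(COCc2ccc(OC)cc2)=C\[C@H]3OC(=O)C(=C)[C@H]13 | intermediate
38 | C14 acetate with free C8 hydroxyl | O[C@H]1C/C(COC(C)=O)=C\CC/C(COCc2ccc(OC)cc2)=C\[C@H]3OC(=O)C(=C)[C@H]13 | intermediate
39 | ethyl 2-(hydroxymethyl)acrylate | C=C(CO)C(=O)OCC | starting material
40 | ethyl 2-[(tert-butyldimethylsilyloxy)methyl]acrylate | C=C(CO[Si](C)(C)C(C)(C)C)C(=O)OCC | intermediate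
41 | 2-[(tert-butyldimethylsilyloxy)methyl]acrylic acid | C=C(CO[Si](C)(C)C(C)(C)C)C(=O)O | intermediate
42 | mixed anhydride of 41 with 2,4,6-trichlorobenzoic acid | C=C(CO[Si](C)(C)C(C)(C)C)C(=O)OC(=O)c1c(Cl)cc(Cl)cc1Cl | intermediate
43 | C8 ester with silyl-protected 2-(hydroxymethyl)acrylate, C15–OPMB | C=C(CO[Si](C)(C)C(C)(C)C)C(=O)O[C@H]1C/C(COC(C)=O)=C\CC/C(COCc2ccc(OC)cc2)=C\[C@H]3OC(=O)C(=C)[C@H]13 | intermediate
44 | C15 allylic alcohol | C=C(CO[Si](C)(C)C(C)(C)C)C(=O)O[C@H]1C/C(COC(C)=O)=C\CC/C(CO)=C\[C@H]2OC(=O)C(=C)[C@H]12 | intermediate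
45 | C15 enal with silyl-protected acrylate | C=C(CO[Si](C)(C)C(C)(C)C)C(=O)O[C@H]1C/C(COC(C)=O)=C\CC/C(C=O)=C\[C@H]2OC(=O)C(=C)[C@H]12 | intermediate
46 | CNP0198933.2, (6R,7R,8S) | C=C(CO)C(=O)O[C@H]1C/C(COC(C)=O)=C\CC/C(C=O)=C\[C@H]2OC(=O)C(=C)[C@H]12 | target

**Count and risks**

Total step count: 29. Longest linear sequence: 25 steps (1–3, 5–10, 12–23, 26–29).

Step 15. What may go wrong: methylene transfer to the other face of C10, since the axial C6 oxygen lies 1,3 to the axial approach path, or enolisation by the basic ylide followed by β-elimination. The fallback sets out from 25 and returns at 26. The ketone is methylenated without base (Zn, CH2Br2, TiCl4, THF/CH2Cl2) to the exocyclic C10=C14 alkene F1. Buffered HF·pyridine then frees the C8 alcohol to give the homoallylic alcohol F2. A hydroxyl-directed epoxidation (VO(acac)2, t-BuOOH, CH2Cl2) delivers oxygen to the alkene face syn to the equatorial C8 hydroxyl, which is the face anti to O6, and leaves C4=C5 alone, giving the epoxy alcohol F3. Silylation with t-BuMe2SiOTf and 2,6-lutidine gives 26.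

Step 17. What may go wrong: attack of the C6 alkoxide on the epoxide methylene C14 to a bridged ether, or hydride shift at C10, outrunning C1–C6 cleavage; the carboxylate may also hold back the titanium. The fallback cleaves the same bond without an epoxide; it sets out from 25 and returns at 28. LiOH opens the lactone to the lithium carboxylate of the β-hydroxy ketone F4. KN(SiMe3)2 and PhN(SO2CF3)2 in THF (−78 → 0 °C) then drive an anionic retro-aldol cleavage of C1–C6, and the C1=C10 enolate, ring-cis because C1–C2 is axial, is trapped as the ten-membered enol triflate F5. Stille coupling with Bu3SnCH2OH (Pd(PPh3)4, LiCl, dioxane, 90 °C) installs C14 and gives 28.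

Step 19. What may go wrong: hydride delivery to the other face of the C6 carbonyl, so that the C6 epimer is formed. The fallback sets out from 30 and returns at 32. The (6R)-hydroxy acid F6 is then closed by acyl substitution with retention (PPTS, CH2Cl2, rt) directly to 32, and step 20 is dropped.

Further compounds
F1 | step 15 | tricyclic lactone with exocyclic C10=C14 alkene and C8–OTBS | O=C1C[C@@H]2[C@@H](O[Si](C)(C)C(C)(C)C)CC(=C)[C@H]3CCC(COCc4ccc(OC)cc4)=C[C@@]23O1
F2 | step 15 | tricyclic lactone with exocyclic C10=C14 alkene and free C8 hydroxyl | O=C1C[C@@H]2[C@@H](O)CC(=C)[C@H]3CCC(COCc4ccc(OC)cc4)=C[C@@]23O1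
F3 | step 15 | tricyclic epoxy lactone with free C8 hydroxyl | O=C1C[C@@H]2[C@@H](O)C[C@]4(CO4)[C@H]3CCC(COCc5ccc(OC)cc5)=C[C@@]23O1
F4 | step 17 | lithium carboxylate of the cis-fused 6-hydroxydecalin-10-one | [Li+].[O-]C(=O)C[C@@H]1[C@@H](O[Si](C)(C)C(C)(C)C)CC(=O)[C@H]2CCC(COCc3ccc(OC)cc3)=C[C@@]12O
F5 | step 17 | ten-membered C10 enol triflate keto acid (C2 and C9 cis on C1=C10) | CC(C)(C)[Si](C)(C)O[C@H]1C/C(OS(=O)(=O)C(F)(F)F)=C\CC/C(COCc2ccc(OC)cc2)=C\C(=O)[C@@H]1CC(=O)O
F6 | step 19 | (6R)-hydroxy acid | CC(C)(C)[Si](C)(C)O[C@H]1C/C(CO[Si](C)(C)C(C)(C)C)=C\CC/C(COCc2ccc(OC)cc2)=C\[C@@H](O)[C@@H]1CC(=O)O
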